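All runs are calculated on assumed constants.

If I follow one molecule of substrate, its fate has a fork: once gone, it ends either as target or as something these readings do not show. So target equals substrate lost times the chance at that fork.

| flask | substrate | first nucleophile | second nucleophile | remark | time |
|---|---|---|---|---|---|
| teal | 31 mM | 4 equiv | 1.3 equiv (in portions, 3) | run made earlier; portions every 15 min |  |
| violet | 48 mM | 4 equiv | 1.3 equiv (in portions, 3) | run made earlier; portions every 15 min |  |
| dawn | 22 mM | 4.00 equiv | 1.30 equiv | everything together at the start | 150 min |
| autumn | 22 mM | 4.00 equiv | 1.30 equiv (in portions, 3) | the portions of second nucleophile follow each other after 15 min, the first at the start | 80 min |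

| run | time / min | target / % | substrate / % |
|---|---|---|---|
| teal | 5.00 | 1.2 | 98.4 |
| teal | 15.0 | 3.1 | 96.1 |
| teal | 25.0 | 4.9 | 93.6 |
| teal | 40.0 | 6.6 | 88.4 |
| teal | 60.0 | 9.3 | 84.4 |
| teal | 80.0 | 11.8 | 81.2 |
| teal | 90.0 | 13.4 | 78.0 |
| violet | 5.00 | 1.0 | 98.2 |
| violet | 15.0 | 3.2 | 95.8 |
| violet | 25.0 | 3.9 | 94.0 |
| violet | 40.0 | 6.5 | 90.6 |
| violet | 60.0 | 9.7 | 84.5 |
| violet | 80.0 | 11.1 | 80.1 |
| violet | 90.0 | 12.9 | 78.3 |

(standard deviation of a reading: 0.5 percentage points)

- a reading or a percentage of target counts all its forms, free or not

* which one finishes higher in amount of target, in percent of the substrate charged ("neither" within 2 percentage points) (dawn / autumn / neither)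
* amount of target at the end, in percent of the substrate charged, dawn
* amount of target at the end, in percent of the substrate charged, autumn

The percent curves of teal and violet overlay, so I pool them. I read a first-order constant of 0.00274 min⁻¹ for the fall of substrate. From 40.0 min to 90.0 min, after the last portion, the pooled target gained per substrate lost reads 0.581. From that I take the fork odds, the selectivity factor written as unseen fate over target with the full second nucleophile present, 0.720, and I assume they scale with the second nucleophile.

In the first instants, I put dawn at these odds, since it holds its full second nucleophile. Autumn doses in 3 portions, so over the first 30.0 min it holds on average half of its charge, which on my assumption halves the odds and lifts the share to 0.735. That head start is worth 1.2 percentage points. In the middle, dawn spends about 10.8% of its second nucleophile by the end, so I hold its odds steady. By its end, I reckon the substrate gone from dawn at 33.7% of the charge, and from autumn at 19.7%. I commit to 19.6% for dawn. For autumn, the recipe of teal and violet, I take their mean at 80.0 min, 11.5%. At my share, the extra substrate gone in dawn is worth 8.1 points of target, more than autumn's head start, so I expect dawn to finish higher.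

The forecast says dawn, with 20.3% for dawn and 11.7% for autumn, on the ground that “The longer time clearly outweighs the small dosing benefit”, and my two figures lie slightly below its two .

The flasks give 16.9% for dawn and 10.9% for autumn, so dawn finishes higher, by 6 points against a margin of 2 points.

    first nucleophile + target ⇌ idle adduct, settled at all times (K = 5.90 L mol⁻¹)
    first nucleophile + intermediate → target (k = 0.300 L mol⁻¹ s⁻¹)
    second nucleophile + intermediate → other capture product (k = 0.810 L mol⁻¹ s⁻¹)
    intermediate → solvolysis product (k = 0.00280 s⁻¹)
    substrate → intermediate (k = 4.50 × 10⁻⁵ s⁻¹)

In autumn, with the first nucleophile as charged, the intermediate's half-life towards target is 0.44 min, against 4.3 h for substrate passing into intermediate. That passage is the rate-limiting step, and at 80.0 min the intermediate stands at 0.0724%, made and used at a ratio of 0.999. Dawn's fork odds came to 0.965, above my 0.720, on 33.3% of substrate lost.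

For autumn read at 30 min, before its last portion, I take the halved odds, 0.360: the share 0.735 on 7.89% lost gives 5.80%. The flask gives 5.02%.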